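**Plan**

- The target is methyl shikimate esterified at O3 and O5 with (E)-3-methylpent-2-enoic acid. Ring atoms: C1 (ester-bearing alkene carbon), C2 (alkene CH), C3–C5 (oxygenated carbons), C6 (CH2).
- Retrosynthetic cuts, in order: the O3 ester, the ring bond C2–C3, the O5 ester (with inversion at C5), the C2–Br bond (back to an acrylate), and the chain bond C5–C6.
- Enabling feature: C2 is the β-carbon of the C1=C2 enoate and its neighbour C3 is a carbinol carbon, so both are naturally electrophilic. Turning C2 into an alkenylmetal that attacks a C3 aldehyde makes the allylic alcohol and the only ring, the cyclohexene, in one event.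
- Forward: a Barbier allylation joins C5–C6, the acrylate becomes an (E)-β-bromoacrylate, O5 is acylated, C3 is brought to the aldehyde, the ring closes through C2–C3, then O3 is acylated and O4 freed.
- Stereochemistry: C4 comes from (R)-glyceraldehyde acetonide, C5 from Felkin–Anh allylation followed by Mitsunobu inversion, and C3 from substrate control in the ring closure. The (E)-acyl alkenes arrive with the acid.

Key step: step 9

Remark: commercial (R)-2,3-O-isopropylideneglyceraldehyde oligomerises on storage and is assumed to be distilled just before use.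
Remark: open-chain intermediates are discussed with the ring numbering (C2 = CHBr carbon, C3 = terminal CH2O or CHO carbon).
Remark: short-lived organometallic and activated species (allylindium, alkenylchromium, oxyphosphonium, alkoxysulfonium, O-acylisourea) are treated as mechanism; the dibromide that persists between the two stages of step 3 is listed as an intermediate.

**Step 1**
Reactants: 1 (R)-2,3-O-isopropylideneglyceraldehyde; 2 methyl 2-(bromomethyl)acrylate
Product: 3 methyl (4S)-4-[(4R)-2,2-dimethyl-1,3-dioxolan-4-yl]-4-hydroxy-2-methylidenebutanoate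
Conditions: In powder, THF/H2O (1:1), rt
Reagents that add atoms: none
Why: Barbier allylation in which the allylindium species formed in situ should add under Felkin–Anh (non-chelation) control, anti to the dioxolane C–O bond, setting the new carbinol centre (future C5) as the anti (4S) isomer while the near-neutral aqueous medium leaves the hydroxy ester unlactonised; the minor syn isomer is removed by chromatography.

**Step 2**
Reactants: 3 methyl (4S)-4-[(4R)-2,2-dimethyl-1,3-dioxolan-4-yl]-4-hydroxy-2-methylidenebutanoate
Product: 4 methyl (4S)-4-[(4R)-2,2-dimethyl-1,3-dioxolan-4-yl]-2-methylidene-4-(triethylsilyloxy)butanoate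
Conditions: TESCl, imidazole, DMF, 0 °C to rt
Reagents that add atoms: chlorotriethylsilane (TESCl), CC[Si](Cl)(CC)CC
Why: Routine silyl ether formation that caps O5 so that the γ-hydroxy ester can neither lactonise under base nor attack the bromonium ion in step 3, and that shields the neighbouring C6 hydrogens.

**Step 3**
Reactants: 4 methyl (4S)-4-[(4R)-2,2-dimethyl-1,3-dioxolan-4-yl]-2-methylidene-4-(triethylsilyloxy)butanoate
Product: 6 methyl (2E,4S)-2-(bromomethylidene)-4-[(4R)-2,2-dimethyl-1,3-dioxolan-4-yl]-4-(triethylsilyloxy)butanoate, via dibromide 5 (not isolated)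
Conditions: Br2, CH2Cl2, −20 to 0 °C, dark; then DBU, 0 °C to rt
Reagents that add atoms: bromine, BrBr
Why: Bromine addition to the 1,1-disubstituted acrylate followed by anti E2 dehydrobromination of the tertiary α-bromide, the sequence known to turn methacrylates into (E)-3-bromomethacrylates, should remove an acidified CH2Br hydrogen in preference to a shielded C6 hydrogen and leave bromine trans to the ester, i.e. (E).

**Step 4**
Reactants: 6 methyl (2E,4S)-2-(bromomethylidene)-4-[(4R)-2,2-dimethyl-1,3-dioxolan-4-yl]-4-(triethylsilyloxy)butanoate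
Product: 7 methyl (2E,4S)-2-(bromomethylidene)-4-[(4R)-2,2-dimethyl-1,3-dioxolan-4-yl]-4-hydroxybutanoate
Conditions: HF·pyridine, pyridine, THF, 0 °C to rt
Reagents that add atoms: none
Why: Buffered fluoride cleavage of the secondary triethylsilyl ether, which should leave the acetonide, the methyl ester and the β-bromoacrylate untouched and, being free of base, should not lactonise the freed γ-hydroxy ester, which is used at once.

**Step 5**
Reactants: 7 methyl (2E,4S)-2-(bromomethylidene)-4-[(4R)-2,2-dimethyl-1,3-dioxolan-4-yl]-4-hydroxybutanoate; 8 (E)-3-methylpent-2-enoic acid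
Product: 9 methyl (2E,4R)-2-(bromomethylidene)-4-[(4R)-2,2-dimethyl-1,3-dioxolan-4-yl]-4-[(2E)-3-methylpent-2-enoyloxy]butanoate
Conditions: PPh3, DIAD, toluene, 0 °C to rt
Reagents that add atoms: none
Why: Mitsunobu esterification in which the carboxylate of 8 displaces the oxyphosphonium group by SN2, inverting C5 to the 4,5-threo configuration of the target and installing the O5 acyl group in the same operation.

**Step 6**
Reactants: 9 methyl (2E,4R)-2-(bromomethylidene)-4-[(4R)-2,2-dimethyl-1,3-dioxolan-4-yl]-4-[(2E)-3-methylpent-2-enoyloxy]butanoate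
Product: 10 methyl (2E,4R,5R)-2-(bromomethylidene)-5,6-dihydroxy-4-[(2E)-3-methylpent-2-enoyloxy]hexanoate
Conditions: AcOH/H2O (4:1), 40 °C
Reagents that add atoms: none
Why: Acid-catalysed hydrolysis of the terminal isopropylidene acetal under conditions mild enough that the esters and the vinyl bromide should survive and acyl migration from O5 stays slow.

**Step 7**
Reactants: 10 methyl (2E,4R,5R)-2-(bromomethylidene)-5,6-dihydroxy-4-[(2E)-3-methylpent-2-enoyloxy]hexanoate
Product: 11 methyl (2E,4R,5R)-2-(bromomethylidene)-4-[(2E)-3-methylpent-2-enoyloxy]-5,6-bis(triethylsilyloxy)hexanoate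
Conditions: TESOTf, 2,6-lutidine, CH2Cl2, −78 °C
Reagents that add atoms: triethylsilyl trifluoromethanesulfonate (TESOTf), CC[Si](CC)(CC)OS(=O)(=O)C(F)(F)F
Why: Silylation with the silyl triflate and a hindered pyridine base at low temperature should cap both hydroxyls before the O5 acyl group can migrate to O4.

**Step 8**
Reactants: 11 methyl (2E,4R,5R)-2-(bromomethylidene)-4-[(2E)-3-methylpent-2-enoyloxy]-5,6-bis(triethylsilyloxy)hexanoate
Product: 12 methyl (2E,4R,5S)-2-(bromomethylidene)-4-[(2E)-3-methylpent-2-enoyloxy]-6-oxo-5-(triethylsilyloxy)hexanoate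
Conditions: (COCl)2, DMSO, CH2Cl2, −78 to −40 °C; then Et3N, −78 to 0 °C, cold buffered work-up
Reagents that add atoms: none
Why: Swern oxidation of a bis-triethylsilyl ether, in which the chlorosulfonium reagent cleaves only the unhindered primary silyl ether and oxidises it in the same flask (the known selective oxidative deprotection of primary triethylsilyl ethers), with the cold work-up limiting β-elimination of the O5 carboxylate.

**Step 9**
Reactants: 12 methyl (2E,4R,5S)-2-(bromomethylidene)-4-[(2E)-3-methylpent-2-enoyloxy]-6-oxo-5-(triethylsilyloxy)hexanoate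
Product: 13 methyl (3R,4R,5R)-3-hydroxy-5-[(2E)-3-methylpent-2-enoyloxy]-4-(triethylsilyloxy)cyclohex-1-ene-1-carboxylate
Conditions: CrCl2 (excess), NiCl2 (cat.), degassed DMF, rt, high dilution (slow addition of 12)
Reagents that add atoms: none
Why: Nozaki–Hiyama–Kishi reaction: divalent chromium reduces NiCl2 to zerovalent nickel, which inserts into the activated C2–Br bond, and transmetalation to trivalent chromium gives an alkenylchromium nucleophile that adds to the C3 aldehyde, forming C2–C3 and the C3 carbinol. The closest known reaction type is the intramolecular Nozaki–Hiyama–Kishi cyclisation of haloalkenes, β-haloacrylates included, onto aldehydes. The cyclohexene ring closes in a 6-exo-trig mode, which the (E)-bromoalkene allows because it holds C2 and the C6 chain on the same side of the double bond. The new C3 centre is controlled by the C4 silyloxy centre: in a half-chair with the C4 and C5 oxygen substituents equatorial, C2 attacks anti to the C4–O bond (polar Felkin–Anh arrangement) and the carbonyl oxygen should sit pseudo-axial, giving the 3,4-cis alcohol. The step needs chemoselectivity for the vinyl bromide and the aldehyde, which is secured because the organochromium species leaves esters, enoates and silyl ethers alone and the aldehyde is the only strongly electrophilic carbonyl; high dilution suppresses intermolecular coupling.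

**Step 10**
Reactants: 13 methyl (3R,4R,5R)-3-hydroxy-5-[(2E)-3-methylpent-2-enoyloxy]-4-(triethylsilyloxy)cyclohex-1-ene-1-carboxylate; 8 (E)-3-methylpent-2-enoic acid
Product: 14 methyl (3R,4S,5R)-3,5-bis[(2E)-3-methylpent-2-enoyloxy]-4-(triethylsilyloxy)cyclohex-1-ene-1-carboxylate
Conditions: DCC, DMAP (cat.), CH2Cl2, 0 °C to rt
Reagents that add atoms: none
Why: Steglich esterification (carbodiimide activation with nucleophilic catalysis) of the only free hydroxyl with retention at C3, under conditions that should neither deconjugate the (E)-enoate nor disturb the silyl ether.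

**Step 11**
Reactants: 14 methyl (3R,4S,5R)-3,5-bis[(2E)-3-methylpent-2-enoyloxy]-4-(triethylsilyloxy)cyclohex-1-ene-1-carboxylate
Product: 15 methyl (3R,4S,5R)-4-hydroxy-3,5-bis[(2E)-3-methylpent-2-enoyloxy]cyclohex-1-ene-1-carboxylate
Conditions: HF·pyridine, pyridine, THF, 0 °C
Reagents that add atoms: none
Why: Buffered fluoride cleavage of the C4 triethylsilyl ether, chosen because neither base nor strong acid is present to move an acyl group from O3 or O5 onto the freed O4.

**Compound list**

1 | (R)-2,3-O-isopropylideneglyceraldehyde | O=C[C@H]1COC(C)(C)O1 | starting material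
2 | methyl 2-(bromomethyl)acrylate | COC(=O)C(=C)CBr | starting material
3 | methyl (4S)-4-[(4R)-2,2-dimethyl-1,3-dioxolan-4-yl]-4-hydroxy-2-methylidenebutanoate (anti adduct) | CC1(C)OC[C@@H](O1)[C@@H](O)CC(=C)C(=O)OC | intermediate
4 | methyl (4S)-4-[(4R)-2,2-dimethyl-1,3-dioxolan-4-yl]-2-methylidene-4-(triethylsilyloxy)butanoate | CC1(C)OC[C@@H](O1)[C@@H](O[Si](CC)(CC)CC)CC(=C)C(=O)OC | intermediate
5 | methyl (4S)-2-bromo-2-(bromomethyl)-4-[(4R)-2,2-dimethyl-1,3-dioxolan-4-yl]-4-(triethylsilyloxy)butanoate (both C2 epimers) | CC1(C)OC[C@@H](O1)[C@@H](O[Si](CC)(CC)CC)CC(Br)(CBr)C(=O)OC | intermediate (not isolated)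
6 | methyl (2E,4S)-2-(bromomethylidene)-4-[(4R)-2,2-dimethyl-1,3-dioxolan-4-yl]-4-(triethylsilyloxy)butanoate | CC1(C)OC[C@@H](O1)[C@@H](O[Si](CC)(CC)CC)C/C(C(=O)OC)=C\Br | intermediate
7 | methyl (2E,4S)-2-(bromomethylidene)-4-[(4R)-2,2-dimethyl-1,3-dioxolan-4-yl]-4-hydroxybutanoate | CC1(C)OC[C@@H](O1)[C@@H](O)C/C(C(=O)OC)=C\Br | intermediate
8 | (E)-3-methylpent-2-enoic acid | CC/C(C)=C/C(=O)O | starting material
9 | methyl (2E,4R)-2-(bromomethylidene)-4-[(4R)-2,2-dimethyl-1,3-dioxolan-4-yl]-4-[(2E)-3-methylpent-2-enoyloxy]butanoate | CC1(C)OC[C@@H](O1)[C@H](OC(=O)/C=C(\C)CC)C/C(C(=O)OC)=C\Br | intermediate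
10 | methyl (2E,4R,5R)-2-(bromomethylidene)-5,6-dihydroxy-4-[(2E)-3-methylpent-2-enoyloxy]hexanoate | OC[C@@H](O)[C@H](OC(=O)/C=C(\C)CC)C/C(C(=O)OC)=C\Br | intermediate
11 | methyl (2E,4R,5R)-2-(bromomethylidene)-4-[(2E)-3-methylpent-2-enoyloxy]-5,6-bis(triethylsilyloxy)hexanoate | CC[Si](CC)(CC)OC[C@@H](O[Si](CC)(CC)CC)[C@H](OC(=O)/C=C(\C)CC)C/C(C(=O)OC)=C\Br | intermediate
12 | methyl (2E,4R,5S)-2-(bromomethylidene)-4-[(2E)-3-methylpent-2-enoyloxy]-6-oxo-5-(triethylsilyloxy)hexanoate (cyclisation precursor) | O=C[C@@H](O[Si](CC)(CC)CC)[C@H](OC(=O)/C=C(\C)CC)C/C(C(=O)OC)=C\Br | intermediate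
13 | methyl (3R,4R,5R)-3-hydroxy-5-[(2E)-3-methylpent-2-enoyloxy]-4-(triethylsilyloxy)cyclohex-1-ene-1-carboxylate (3,4-cis, 4,5-trans; shikimate configuration) | O[C@@H]1C=C(C(=O)OC)C[C@@H](OC(=O)/C=C(\C)CC)[C@@H]1O[Si](CC)(CC)CC | intermediate
14 | methyl (3R,4S,5R)-3,5-bis[(2E)-3-methylpent-2-enoyloxy]-4-(triethylsilyloxy)cyclohex-1-ene-1-carboxylate | CC/C(C)=C/C(=O)O[C@@H]1C=C(C(=O)OC)C[C@@H](OC(=O)/C=C(\C)CC)[C@@H]1O[Si](CC)(CC)CC | intermediate
15 | methyl (3R,4S,5R)-4-hydroxy-3,5-bis[(2E)-3-methylpent-2-enoyloxy]cyclohex-1-ene-1-carboxylate | CC/C(C)=C/C(=O)O[C@@H]1C=C(C(=O)OC)C[C@@H](OC(=O)/C=C(\C)CC)[C@@H]1O | target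

**Step count and risks**

Total step count: 11. Longest linear sequence: 11 steps (1 to 15).

The three steps most likely to fail:

Step 9 (ring closure). The alkenylchromium may be delivered to the other face of the aldehyde, for instance through a four-centre arrangement that prefers a pseudo-equatorial carbonyl oxygen, so facial selectivity at C3 may be poor or reversed. Fallback: setting out from 12, the same CrCl2/NiCl2 cyclisation is then used as a route to the 3,4-trans alcohol, methyl (3S,4R,5R)-3-hydroxy-5-[(2E)-3-methylpent-2-enoyloxy]-4-(triethylsilyloxy)cyclohex-1-ene-1-carboxylate F1. This alcohol is esterified with 8 under Mitsunobu conditions (PPh3, DIAD, toluene, 0 °C), where SN2 displacement at the allylic C3 inverts the centre; attack at the fully substituted, ester-bearing C1 should not compete. The fallback comes back to the route at 14 and replaces step 10.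

Step 3 (bromination and dehydrobromination). The base may remove a C6 hydrogen instead of a CH2Br hydrogen, or elimination may run through the rotamer that places bromine cis to the ester, which would erode regio- and (E)-selectivity. Fallback: setting out from 3, acid-catalysed lactonisation (camphorsulfonic acid cat., CH2Cl2, rt) should give the α-methylene lactone (5S)-5-[(4R)-2,2-dimethyl-1,3-dioxolan-4-yl]-3-methylideneoxolan-2-one F2. Treatment with Br2 and then DBU, the sequence established for α-methylene-γ-butyrolactones, should lead by way of the dibromolactone F3 to the (E)-bromomethylidene lactone F4; in the five-membered ring the C6 hydrogens cannot become anti-periplanar to the C1–Br bond, so only the exocyclic elimination is open. Opening with LiOH (one equivalent, THF/H2O, 0 °C) gives the lithium hydroxy-carboxylate F5, and MeI in DMF methylates it to 7, where the route resumes; steps 2 and 4 are then not needed.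

Step 5 (Mitsunobu inversion). Displacement at the crowded oxyphosphonium centre next to the dioxolane by a weakly acidic carboxylic acid may be slow, letting elimination toward C6 or participation of the methyl ester carbonyl compete. Fallback: setting out from 7, ClCH2SO2Cl and pyridine (CH2Cl2, 0 °C) give the chloromethanesulfonate F6. This sulfonate is displaced with inversion by the cesium salt of 8 (8, Cs2CO3, 18-crown-6, toluene, 50 °C), a sulfonate displacement in place of the redox condensation, and the fallback comes back to the route at 9.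

**Further compounds**

F1 | step 9 | methyl (3S,4R,5R)-3-hydroxy-5-[(2E)-3-methylpent-2-enoyloxy]-4-(triethylsilyloxy)cyclohex-1-ene-1-carboxylate | O[C@H]1C=C(C(=O)OC)C[C@@H](OC(=O)/C=C(\C)CC)[C@@H]1O[Si](CC)(CC)CC
F2 | step 3 | (5S)-5-[(4R)-2,2-dimethyl-1,3-dioxolan-4-yl]-3-methylideneoxolan-2-one | CC1(C)OC[C@@H](O1)[C@@H]1CC(=C)C(=O)O1
F3 | step 3 | (5S)-3-bromo-3-(bromomethyl)-5-[(4R)-2,2-dimethyl-1,3-dioxolan-4-yl]oxolan-2-one (both C3 epimers) | CC1(C)OC[C@@H](O1)[C@@H]1CC(Br)(CBr)C(=O)O1
F4 | step 3 | (3E,5S)-3-(bromomethylidene)-5-[(4R)-2,2-dimethyl-1,3-dioxolan-4-yl]oxolan-2-one | CC1(C)OC[C@@H](O1)[C@@H]1C/C(=C\Br)C(=O)O1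
F5 | step 3 | lithium (2E,4S)-2-(bromomethylidene)-4-[(4R)-2,2-dimethyl-1,3-dioxolan-4-yl]-4-hydroxybutanoate | CC1(C)OC[C@@H](O1)[C@@H](O)C/C(C(=O)[O-])=C\Br.[Li+]
F6 | step 5 | methyl (2E,4S)-2-(bromomethylidene)-4-[(chloromethanesulfonyl)oxy]-4-[(4R)-2,2-dimethyl-1,3-dioxolan-4-yl]butanoate | CC1(C)OC[C@@H](O1)[C@@H](OS(=O)(=O)CCl)C/C(C(=O)OC)=C\Br
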